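**Strategy.** Ring A is disconnected at C8–C8a and C4a–C5, back to a preformed 2-aryl-3-benzyloxy-4-pyranone (rings C and B) and a four-carbon squarate unit. The feature exploited is the run of four oxygenated carbons C5–C8 of ring A beside the C4a–C8a double bond that ring A shares with pyranone ring C. In one operation, heating a 4-hydroxy-4-pyranonylcyclobutenone opens the four-membered ring to a dienylketene that closes onto the pyranone CH, forming C8–C8a and ring A as a 5,8-hydroquinone with 6-OMe and 7-OtBu in place. The precursor is a tertiary carbinol linking pyranone C5 to a cyclobutenone bearing methoxy next to the carbinol and tert-butoxy next to the carbonyl.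

Key step: step 8

Assumptions and remarks on the chemistry:
- 3-Bromofuran, 3,4-bis(benzyloxy)benzaldehyde, dimethyl squarate and tert-butyl 2,2,2-trichloroacetimidate are taken as purchasable. All chiral intermediates are racemic, which is harmless because no stereocentre reaches the target.
- A furyl carbinol with no substituent on furan C3 ends one oxidation level below a 3-hydroxy-4-pyranone after oxidative ring expansion, so rearrangement alone cannot deliver it. The bromine on furan C3 is carried so that it can leave as HBr in step 2, which makes that step redox-neutral.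
- Numbering: the carbon attacked by the ketene in step 8 is the CH next to the ring oxygen, C6 of pyranone 8. In the name of 13 the same atom is C2 of the pyran-3-yl group, and it becomes C8a of the flavone.

Step 1
Reactants: 1 3-bromofuran; 2 3,4-bis(benzyloxy)benzaldehyde
Product: 4 [3,4-bis(benzyloxy)phenyl](3-bromofuran-2-yl)methanol (racemic), via (3-bromofuran-2-yl)lithium 3 (not isolated)
Conditions: LiN(iPr)2 (LDA), THF, −78 °C; then 2, −78 °C; then H2O
Reagents that add atoms: none
Why: Directed deprotonation removes the C2 proton of 3-bromofuran (flanked by O and Br) at −78 °C without halogen migration, and the furyllithium adds 1,2 to the aldehyde; the carbinol centre forms racemic and is destroyed in step 2.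

Step 2
Reactants: 4 [3,4-bis(benzyloxy)phenyl](3-bromofuran-2-yl)methanol
Product: 6 2-[3,4-bis(benzyloxy)phenyl]-3-hydroxy-4H-pyran-4-one, via bromo hemiacetal 5 (not isolated)
Conditions: NBS (1.0 equiv), NaHCO3, THF/H2O, 0 °C; then 2 M aq H2SO4, 65 °C
Reagents that add atoms: water, O
Why: Achmatowicz rearrangement gives the 4-bromo-6-hydroxy-2H-pyran-3(6H)-one, which in hot aqueous acid enolises toward C2, ionises at C6 to a 4-bromo-3-hydroxypyrylium ion, takes up water at C4 and loses HBr, the halopyranone-to-γ-pyrone conversion known from maltol manufacture; the stereocentres of 5 vanish.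

Step 3
Reactants: 6 2-[3,4-bis(benzyloxy)phenyl]-3-hydroxy-4H-pyran-4-one
Product: 7 3-(benzyloxy)-2-[3,4-bis(benzyloxy)phenyl]-4H-pyran-4-one
Conditions: BnBr, K2CO3, DMF, 50 °C
Reagents that add atoms: benzyl bromide, BrCc1ccccc1
Why: Williamson etherification of the acidic enolic 3-hydroxyl, as in the benzylation of maltol; no other nucleophilic site is present.

Step 4
Reactants: 7 3-(benzyloxy)-2-[3,4-bis(benzyloxy)phenyl]-4H-pyran-4-one
Product: 8 3-(benzyloxy)-2-[3,4-bis(benzyloxy)phenyl]-5-iodo-4H-pyran-4-one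
Conditions: I2 (1.5 equiv), pyridine, DMAP (0.2 equiv), CH2Cl2, 0 °C to rt
Reagents that add atoms: iodine, II
Why: Amine-assisted α-iodination of an enone (conjugate addition of the pyridine base at C6, iodination of the enolate at C5, loss of the pyridinium) places iodine on the α-carbon of the vinylogous ester only, and molecular iodine without an activator should leave the dialkoxyphenyl ring alone.

Step 5
Reactants: 9 dimethyl squarate
Product: 10 3-hydroxy-4-methoxycyclobut-3-ene-1,2-dione
Conditions: NaOH (1.0 equiv), THF/H2O, 0 °C; then HCl (1.0 equiv)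
Reagents that add atoms: sodium hydroxide, [Na+].[OH-]
Why: Saponification of a vinylogous ester by addition–elimination stops after one methoxy group, because the vinylogous carboxylate formed is deactivated toward a second attack.

Step 6
Reactants: 10 3-hydroxy-4-methoxycyclobut-3-ene-1,2-dione
Product: 11 3-tert-butoxy-4-methoxycyclobut-3-ene-1,2-dione
Conditions: tert-butyl 2,2,2-trichloroacetimidate (2.5 equiv), CH2Cl2/cyclohexane, rt
Reagents that add atoms: tert-butyl 2,2,2-trichloroacetimidate, CC(C)(C)OC(=N)C(Cl)(Cl)Cl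
Why: Imidate tert-butylation of a strong vinylogous carboxylic acid, which protonates the imidate itself; both nucleophilic oxygens of the squarate anion lead to the same 1,2-diester, so no positional isomer can form.

Step 7
Reactants: 8 3-(benzyloxy)-2-[3,4-bis(benzyloxy)phenyl]-5-iodo-4H-pyran-4-one; 11 3-tert-butoxy-4-methoxycyclobut-3-ene-1,2-dione
Product: 13 4-{5-(benzyloxy)-6-[3,4-bis(benzyloxy)phenyl]-4-oxo-4H-pyran-3-yl}-2-tert-butoxy-4-hydroxy-3-methoxycyclobut-2-en-1-one (racemic), via pyranonylmagnesium chloride 12 (not isolated)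
Conditions: iPrMgCl·LiCl (1.05 equiv), THF, −40 °C; then 11, −78 °C; then H2O
Reagents that add atoms: none
Why: Iodine–magnesium exchange on a cyclic α-iodo-β-alkoxy enone is faster than addition of iPrMgCl to the pyranone and gives an alkenyl Grignard that is stable in the cold; it adds 1,2 to the squarate carbonyl flanked by the small methoxy group because the tert-butoxy group shields the other one, and the carbinol centre forms racemic with no control needed.

Step 8
Reactants: 13 4-{5-(benzyloxy)-6-[3,4-bis(benzyloxy)phenyl]-4-oxo-4H-pyran-3-yl}-2-tert-butoxy-4-hydroxy-3-methoxycyclobut-2-en-1-one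
Product: 16 3-(benzyloxy)-2-[3,4-bis(benzyloxy)phenyl]-7-tert-butoxy-5,8-dihydroxy-6-methoxy-4H-chromen-4-one, via (Z)-dienylketene 14 (not isolated), via 8aH-chromenedione 15 (not isolated)
Conditions: degassed toluene (0.02 M), 110 °C, Ar
Reagents that add atoms: none
Why: Heat opens the cyclobutenone by conrotatory 4π cleavage of the C(=O)–C(OH) bond to the (Z)-dienylketene 14, whose ketene carbon then bonds to the unsubstituted pyranone CH next to the ring oxygen in a thermally allowed disrotatory 6π electrocyclisation, and tautomerisation of dienone 15 gives hydroquinone 16. The closest known reaction type is the thermal ring expansion of squarate-derived 4-aryl- and 4-alkenyl-4-hydroxycyclobutenones to hydroquinones (Moore rearrangement), here with the pyranone C5=C6 bond as the alkenyl partner. Ring A is closed by this 6π electrocyclisation, which makes the C8–C8a bond; the C4a–C5 bond is already present from step 7. No stereocentre is set, since the carbinol carbon of 13 becomes sp2 C5 and the sp3 C8a of 15 is lost on enolisation. The step needs outward rotation of the hydroxyl and inward rotation of the pyranonyl group, which the donor character of the hydroxyl secures, and closure at carbon, which is secured because the only other ring atom next to the point of attachment is the C4 carbonyl carbon. Because the ketene carbon becomes C8 and the carbinol carbon C5, the squarate delivers all four ring-A oxygens, with methoxy on C6 and tert-butoxy on C7.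

Step 9
Reactants: 16 3-(benzyloxy)-2-[3,4-bis(benzyloxy)phenyl]-7-tert-butoxy-5,8-dihydroxy-6-methoxy-4H-chromen-4-one
Product: 17 3-(benzyloxy)-2-[3,4-bis(benzyloxy)phenyl]-7-tert-butoxy-5-hydroxy-6,8-dimethoxy-4H-chromen-4-one
Conditions: MeI (1.2 equiv), K2CO3 (1.5 equiv), degassed DMF, rt, Ar
Reagents that add atoms: iodomethane, CI
Why: Williamson methylation takes the free 8-hydroxyl, because the 5-hydroxyl is held in a hydrogen bond to the C4 carbonyl and is far less acidic and nucleophilic under mild carbonate conditions.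

Step 10
Reactants: 17 3-(benzyloxy)-2-[3,4-bis(benzyloxy)phenyl]-7-tert-butoxy-5-hydroxy-6,8-dimethoxy-4H-chromen-4-one
Product: 18 3-(benzyloxy)-2-[3,4-bis(benzyloxy)phenyl]-5,7-dihydroxy-6,8-dimethoxy-4H-chromen-4-one
Conditions: TFA/CH2Cl2 (1:4), 0 °C
Reagents that add atoms: none
Why: Acidolysis of the aryl tert-butyl ether through the tert-butyl cation is fast in dilute TFA, while benzyl and methyl aryl ethers are stable under these conditions.

Step 11
Reactants: 18 3-(benzyloxy)-2-[3,4-bis(benzyloxy)phenyl]-5,7-dihydroxy-6,8-dimethoxy-4H-chromen-4-one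
Product: 19 2-(3,4-dihydroxyphenyl)-3,5,7-trihydroxy-6,8-dimethoxy-4H-chromen-4-one (target)
Conditions: H2 (1 atm), 10% Pd/C, THF/MeOH, rt
Reagents that add atoms: none
Why: Catalytic hydrogenolysis cleaves the three benzyl ethers, while the tetrasubstituted C2=C3 bond of the flavonol and the methyl ethers are not reduced under these conditions.

**Compound list**

1 | 3-bromofuran | Brc1ccoc1 | starting material
2 | 3,4-bis(benzyloxy)benzaldehyde | O=Cc1ccc(OCc2ccccc2)c(OCc2ccccc2)c1 | starting material
3 | (3-bromofuran-2-yl)lithium | [Li]c1occc1Br | intermediate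
4 | [3,4-bis(benzyloxy)phenyl](3-bromofuran-2-yl)methanol (racemic) | OC(c1occc1Br)c1ccc(OCc2ccccc2)c(OCc2ccccc2)c1 | intermediate
5 | 2-[3,4-bis(benzyloxy)phenyl]-4-bromo-6-hydroxy-2H-pyran-3(6H)-one (racemic, mixture of diastereomers) | OC1C=C(Br)C(=O)C(c2ccc(OCc3ccccc3)c(OCc3ccccc3)c2)O1 | intermediate
6 | 2-[3,4-bis(benzyloxy)phenyl]-3-hydroxy-4H-pyran-4-one | O=c1ccoc(-c2ccc(OCc3ccccc3)c(OCc3ccccc3)c2)c1O | intermediate
7 | 3-(benzyloxy)-2-[3,4-bis(benzyloxy)phenyl]-4H-pyran-4-one | O=c1ccoc(-c2ccc(OCc3ccccc3)c(OCc3ccccc3)c2)c1OCc1ccccc1 | intermediate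
8 | 3-(benzyloxy)-2-[3,4-bis(benzyloxy)phenyl]-5-iodo-4H-pyran-4-one | O=c1c(I)coc(-c2ccc(OCc3ccccc3)c(OCc3ccccc3)c2)c1OCc1ccccc1 | intermediate
9 | dimethyl squarate (3,4-dimethoxycyclobut-3-ene-1,2-dione) | COC1=C(OC)C(=O)C1=O | starting material
10 | 3-hydroxy-4-methoxycyclobut-3-ene-1,2-dione | COC1=C(O)C(=O)C1=O | intermediate
11 | 3-tert-butoxy-4-methoxycyclobut-3-ene-1,2-dione | COC1=C(OC(C)(C)C)C(=O)C1=O | intermediate
12 | {5-(benzyloxy)-6-[3,4-bis(benzyloxy)phenyl]-4-oxo-4H-pyran-3-yl}magnesium chloride | O=c1c([Mg]Cl)coc(-c2ccc(OCc3ccccc3)c(OCc3ccccc3)c2)c1OCc1ccccc1 | intermediate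
13 | 4-{5-(benzyloxy)-6-[3,4-bis(benzyloxy)phenyl]-4-oxo-4H-pyran-3-yl}-2-tert-butoxy-4-hydroxy-3-methoxycyclobut-2-en-1-one (racemic) | COC1=C(OC(C)(C)C)C(=O)C1(O)C1=COC(c2ccc(OCc3ccccc3)c(OCc3ccccc3)c2)=C(OCc2ccccc2)C1=O | intermediate
14 | (3Z)-4-{5-(benzyloxy)-6-[3,4-bis(benzyloxy)phenyl]-4-oxo-4H-pyran-3-yl}-2-tert-butoxy-4-hydroxy-3-methoxybuta-1,3-dien-1-one | O=C=C(OC(C)(C)C)/C(OC)=C(/O)C1=COC(c2ccc(OCc3ccccc3)c(OCc3ccccc3)c2)=C(OCc2ccccc2)C1=O | intermediate
15 | 3-(benzyloxy)-2-[3,4-bis(benzyloxy)phenyl]-7-tert-butoxy-5-hydroxy-6-methoxy-8aH-chromene-4,8-dione (racemic) | COC1=C(OC(C)(C)C)C(=O)C2OC(c3ccc(OCc4ccccc4)c(OCc4ccccc4)c3)=C(OCc3ccccc3)C(=O)C2=C1O | intermediate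
16 | 3-(benzyloxy)-2-[3,4-bis(benzyloxy)phenyl]-7-tert-butoxy-5,8-dihydroxy-6-methoxy-4H-chromen-4-one | COc1c(OC(C)(C)C)c(O)c2oc(-c3ccc(OCc4ccccc4)c(OCc4ccccc4)c3)c(OCc3ccccc3)c(=O)c2c1O | intermediate
17 | 3-(benzyloxy)-2-[3,4-bis(benzyloxy)phenyl]-7-tert-butoxy-5-hydroxy-6,8-dimethoxy-4H-chromen-4-one | COc1c(OC(C)(C)C)c(OC)c2oc(-c3ccc(OCc4ccccc4)c(OCc4ccccc4)c3)c(OCc3ccccc3)c(=O)c2c1O | intermediate
18 | 3-(benzyloxy)-2-[3,4-bis(benzyloxy)phenyl]-5,7-dihydroxy-6,8-dimethoxy-4H-chromen-4-one | COc1c(O)c(OC)c2oc(-c3ccc(OCc4ccccc4)c(OCc4ccccc4)c3)c(OCc3ccccc3)c(=O)c2c1O | intermediate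
19 | 2-(3,4-dihydroxyphenyl)-3,5,7-trihydroxy-6,8-dimethoxy-4H-chromen-4-one | COc1c(O)c(OC)c2oc(-c3ccc(O)c(O)c3)c(O)c(=O)c2c1O | target

**Count and risks**

Total step count: 11. Longest linear sequence: 9 steps (steps 1, 2, 3, 4, 7, 8, 9, 10, 11); the squarate branch (steps 5 and 6) joins at step 7.

Steps most likely to fail, riskiest first:

1. Step 8. The ketene may be consumed by hydroxyl groups of a second molecule before it closes onto the electron-poor, partly aromatic pyranone double bond, and the free electron-rich hydroquinone may be lost to air oxidation during isolation. The fallback removes every free hydroxyl from the pericyclic step and lets a protecting group, not the hydrogen bond, tell the two new phenols apart. Setting out from 13, silylation (TESOTf, 2,6-lutidine, CH2Cl2, −78 °C) should give the triethylsilyl ether F1. Thermolysis in toluene at 110 °C should give the 8-hydroxy-5-(triethylsilyloxy)chromenone F2, in which only the ketene-derived oxygen is free. Methylation (MeI, K2CO3, DMF) should give the 8-methyl ether F3. TFA in wet CH2Cl2 then removes the silyl and tert-butyl groups together, and the route is rejoined at 18.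

2. Step 7. Discrimination between the two squarate carbonyl groups may be insufficient, which would exchange the substituents that end up on C6 and C7. The fallback uses a symmetrical squarate, so the site of addition no longer matters, and then differentiates O6 from O7 by the acidity order of 5,6,7-trihydroxyflavones. Setting out from 8 (through 12), addition to purchased di-tert-butyl squarate should give the di-tert-butoxy carbinol F4. Thermolysis as in step 8 should give the 6,7-di-tert-butoxy hydroquinone F5, and methylation of the unchelated 8-hydroxyl the methyl ether F6. TFA should then give the 5,6,7-trihydroxy-8-methoxy compound F7. One equivalent of BnBr with K2CO3 should benzylate the most acidic 7-hydroxyl to the 7-benzyl ether F8. MeI with K2CO3 should methylate the 6-hydroxyl, the chelated 5-hydroxyl staying free, to give the tetrabenzyl ether F9. Hydrogenolysis of the four benzyl ethers brings the route back at 19.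

3. Step 4. There may be no conversion because the pyridine base does not add reversibly to the pyranone; forcing the reaction with a stronger electrophilic iodine source risks iodination of the dialkoxyphenyl ring. The fallback is stoichiometric ring opening and iodine-triggered reclosure, the way 3-iodochromones are made from enaminones. Setting out from 7, pyrrolidine in MeOH should open the pyranone at C6 to the enaminone F10. I2 in CHCl3/pyridine should then iodinate the enamine carbon, after which the enol oxygen recloses the ring with loss of pyrrolidine, and the route is rejoined at 8.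

**Further compounds**

F1 | step 8 | 4-{5-(benzyloxy)-6-[3,4-bis(benzyloxy)phenyl]-4-oxo-4H-pyran-3-yl}-2-tert-butoxy-3-methoxy-4-[(triethylsilyl)oxy]cyclobut-2-en-1-one (racemic) | COC1=C(OC(C)(C)C)C(=O)C1(O[Si](CC)(CC)CC)C1=COC(c2ccc(OCc3ccccc3)c(OCc3ccccc3)c2)=C(OCc2ccccc2)C1=O
F2 | step 8 | 3-(benzyloxy)-2-[3,4-bis(benzyloxy)phenyl]-7-tert-butoxy-8-hydroxy-6-methoxy-5-[(triethylsilyl)oxy]-4H-chromen-4-one | COc1c(OC(C)(C)C)c(O)c2oc(-c3ccc(OCc4ccccc4)c(OCc4ccccc4)c3)c(OCc3ccccc3)c(=O)c2c1O[Si](CC)(CC)CC
F3 | step 8 | 3-(benzyloxy)-2-[3,4-bis(benzyloxy)phenyl]-7-tert-butoxy-6,8-dimethoxy-5-[(triethylsilyl)oxy]-4H-chromen-4-one | COc1c(OC(C)(C)C)c(OC)c2oc(-c3ccc(OCc4ccccc4)c(OCc4ccccc4)c3)c(OCc3ccccc3)c(=O)c2c1O[Si](CC)(CC)CC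
F4 | step 7 | 4-{5-(benzyloxy)-6-[3,4-bis(benzyloxy)phenyl]-4-oxo-4H-pyran-3-yl}-2,3-di-tert-butoxy-4-hydroxycyclobut-2-en-1-one (racemic) | CC(C)(C)OC1=C(OC(C)(C)C)C(=O)C1(O)C1=COC(c2ccc(OCc3ccccc3)c(OCc3ccccc3)c2)=C(OCc2ccccc2)C1=O
F5 | step 7 | 3-(benzyloxy)-2-[3,4-bis(benzyloxy)phenyl]-6,7-di-tert-butoxy-5,8-dihydroxy-4H-chromen-4-one | CC(C)(C)Oc1c(OC(C)(C)C)c(O)c2oc(-c3ccc(OCc4ccccc4)c(OCc4ccccc4)c3)c(OCc3ccccc3)c(=O)c2c1O
F6 | step 7 | 3-(benzyloxy)-2-[3,4-bis(benzyloxy)phenyl]-6,7-di-tert-butoxy-5-hydroxy-8-methoxy-4H-chromen-4-one | CC(C)(C)Oc1c(OC(C)(C)C)c(OC)c2oc(-c3ccc(OCc4ccccc4)c(OCc4ccccc4)c3)c(OCc3ccccc3)c(=O)c2c1O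
F7 | step 7 | 3-(benzyloxy)-2-[3,4-bis(benzyloxy)phenyl]-5,6,7-trihydroxy-8-methoxy-4H-chromen-4-one | COc1c(O)c(O)c(O)c2c(=O)c(OCc3ccccc3)c(-c3ccc(OCc4ccccc4)c(OCc4ccccc4)c3)oc12
F8 | step 7 | 3,7-bis(benzyloxy)-2-[3,4-bis(benzyloxy)phenyl]-5,6-dihydroxy-8-methoxy-4H-chromen-4-one | COc1c(OCc2ccccc2)c(O)c(O)c2c(=O)c(OCc3ccccc3)c(-c3ccc(OCc4ccccc4)c(OCc4ccccc4)c3)oc12
F9 | step 7 | 3,7-bis(benzyloxy)-2-[3,4-bis(benzyloxy)phenyl]-5-hydroxy-6,8-dimethoxy-4H-chromen-4-one | COc1c(OCc2ccccc2)c(OC)c(O)c2c(=O)c(OCc3ccccc3)c(-c3ccc(OCc4ccccc4)c(OCc4ccccc4)c3)oc12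
F10 | step 4 | (4E)-2-(benzyloxy)-1-[3,4-bis(benzyloxy)phenyl]-5-(pyrrolidin-1-yl)pent-4-ene-1,3-dione (racemic keto form of the enolised diketone) | O=C(c1ccc(OCc2ccccc2)c(OCc2ccccc2)c1)C(OCc1ccccc1)C(=O)/C=C/N1CCCC1
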